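(Readings and results are simulated for an exercise, and the scatter is random.)

**Easy step.** The west run, with 1.5 M of leaving ligand, holds 60% of its starting complex at 6.00 d, more than the 51% of the north-west run with 0.67 M. Even in that north-west run, starting complex stands above its nearest rival, 11% of complex with one exchanged, so starting complex is the amount we follow. Larch and birch share one charge between these runs, 1.00 M of leaving ligand, and differ in the time they are read.

in all of them: starting complex 0.50 M
- north-west: incoming ligand 0.55 M; leaving ligand 0.67 M; run made earlier
- west: incoming ligand 0.55 M; leaving ligand 1.5 M; run made earlier
- larch: incoming ligand 0.550 M; leaving ligand 1.00 M; time 6.0 d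
- birch: incoming ligand 0.550 M; leaving ligand 1.00 M; time 12 d

| run | time / d | isomer of the product / % | complex with two exchanged / % | starting complex / % | complex with one exchanged / % |
|---|---|---|---|---|---|
| north-west | 1.04 | 2 | 13 | 69 | 11 |
| north-west | 2.08 | 6 | 14 | 57 | 15 |
| north-west | 3.00 | 7 | 10 | 59 | 14 |
| north-west | 4.00 | 7 | 8 | 53 | 12 |
| north-west | 5.00 | 9 | 8 | 52 | 11 |
| north-west | 6.00 | 6 | 8 | 51 | 11 |
| north-west | 8.00 | 7 | 8 | 47 | 10 |
| west | 1.04 | 2 | 6 | 74 | 12 |
| west | 2.08 | 6 | 9 | 66 | 11 |
| west | 3.00 | 6 | 7 | 63 | 9 |
| west | 4.00 | 1 | 8 | 61 | 10 |
| west | 5.00 | 5 | 5 | 61 | 9 |
| west | 6.00 | 4 | 4 | 60 | 8 |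
| west | 8.00 | 3 | 7 | 51 | 7 |

(scatter of a reading: 1.5 percentage points)



* which of these there is most of at the end, counted by the starting complex in it, larch (isomer of the product / complex with two exchanged / complex with one exchanged / starting complex)
* which of these there is most of at the end, counted by the starting complex in it, birch (isomer of the product / complex with two exchanged / complex with one exchanged / starting complex)
* amount of the one of these that there is most of at the end, in percent of the starting complex charged, larch
* amount of the one of these that there is most of at the end, in percent of the starting complex charged, birch

**Hand chain.** Those two readings of starting complex give a slope of 0.108 /M of the charge, which puts larch near 54.6%. Birch is larch left longer. From 3.00 d to 8.00 d the two runs lose on average 0.0439 /d of what remains, so if that holds, birch stands near 41.9%.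

**Weak link.** The slope rests on a difference of 9 percentage points between two readings, each with a scatter of 1.5 points. So we average the last 4 readings of each run, whose times centre near 6.0 d. This gives 0.0904 /M for the ligand gain, the share of the charge held as starting complex per molar of added leaving ligand, with the time and the other charges held. We commit to starting complex in both flasks, larch at 53.7% and birch at 41.3%.

**The forecast.** The forecast also names starting complex for larch and starting complex for birch, at 55% and 45%, holding that the “slow phase loses about 3.5% of what remains per day”. Our birch figure is lower.

**The flask.** Larch gives starting complex at 52.5%, and birch gives starting complex at 41.5%. The forecast stands within its margin. Starting complex remains ahead of the three others asked about in larch and in birch.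

    starting complex + incoming ligand ⇌ leaving ligand + complex with one exchanged (K = 1.30, k = 0.0500 /M/h)
    complex with one exchanged + incoming ligand ⇌ leaving ligand + complex with two exchanged (K = 4.10, k = 0.450 /M/h)
    complex with two exchanged + incoming ligand ⇌ leaving ligand + complex with three exchanged (K = 0.340, k = 0.110 /M/h)
    complex with one exchanged → decomposed reagent (k = 0.0170 /h)
    incoming ligand ⇌ dormant form (K = 0.190, k = 0.0160 /h)
    complex with two exchanged ⇌ isomer of the product (K = 0.920, k = 0.0110 /h)

**Neighbour flask.** Without scatter, the north-west flask holds 49.3% at 6.0 d. The ligand gain adds 3 points for the step to larch, which stands 3.2 points higher. The neighbour flask is larch with 1.7 M of leaving ligand, so the same gain carries larch's value to 58.8%. That neighbour flask holds 58.3% of starting complex at 6.00 d.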